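**Plan**
- Bisoflavolin G has no stereocentre. The retrosynthesis first cuts the four O–CH3 bonds, then O1–C2 and C2–C3 of the daidzein pyranone (a one-carbon unit), which leaves a 2-hydroxydeoxybenzoin.
- The enabling feature is ring A of the daidzein half: C8a–O, C8–OAr and C7–O are contiguous and sit beside the acyl-bearing C4a, with C5 and C6 unsubstituted. A 2,3-dioxygenated 4-alkenylcyclobutenone delivers exactly this pattern on ring expansion, so the C4a–C8a bond is cut.
- The cyclobutenone is cut at its C4–alkenyl bond (palladium coupling of a 4-chloride with a β-stannyl enone) and traced back to a squarate. The hindered C8–O–aryl bond is made as an ester bond between squaric acid dichloride and the 4'-OH of 8-chloro-5,7-di-O-methylgenistein.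
- Forward order: the pyranone of the chlorinated half is made first. Then follow the diaryl squarate, reduction, exchange of the β-aryloxy group for methoxy, the chloride and the coupling. Ring A of the daidzein half forms in the key step, its pyranone closes last, and global demethylation ends the route.
- Stereochemistry: the C4 centre of the cyclobutenones is racemic and is erased on aromatisation, and the E geometry of the stannane also disappears in ring A.

Key step: step 9

Assumption: 2-chloro-3,5-dimethoxyphenol, squaric acid dichloride and (E)-1,2-bis(tributylstannyl)ethene are taken as purchasable. Phenoxide is a better leaving group than methoxide, so the aryl ether is made from the squaryl chloride and not by exchange on dimethyl squarate.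

Notation: ArO stands for the 4-(8-chloro-5,7-dimethoxy-4-oxo-4H-chromen-3-yl)phenoxy group.

**Route**

Step 1
Reactants: 1 2-chloro-3,5-dimethoxyphenol; 2 4-hydroxyphenylacetic acid
Product: 4 8-chloro-3-(4-hydroxyphenyl)-5,7-dimethoxy-4H-chromen-4-one, via 2-hydroxydeoxybenzoin 3 (not isolated)
Conditions: BF3·OEt2 (neat), 85 °C; then DMF, MsCl, 70 °C; aq. NaOAc work-up
Reagents that add atoms: N,N-dimethylformamide, CN(C)C=O
Why: BF3-promoted Friedel–Crafts acylation should occur at C6, the only free position ortho to the phenol, and the chelated deoxybenzoin is then formylated at its methylene by the DMF/MsCl Vilsmeier-type reagent and closes to the pyranone (one-pot deoxybenzoin isoflavone synthesis), leaving the remote 4'-OH free.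

Step 2
Reactants: 4 8-chloro-3-(4-hydroxyphenyl)-5,7-dimethoxy-4H-chromen-4-one (2.05 equiv); 5 squaric acid dichloride (3,4-dichlorocyclobut-3-ene-1,2-dione)
Product: 6 3,4-bis(ArO)cyclobut-3-ene-1,2-dione (diaryl squarate)
Conditions: iPr2NEt (2.2 equiv), CH2Cl2, –20 °C to rt
Reagents that add atoms: none
Why: Squaric acid dichloride is a vinylogous acid chloride, so each chloride should be displaced by the phenoxide through addition–elimination (esterification of squaryl dichloride with phenols), and this forms the future C8–O–aryl bond without any aryl coupling.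

Step 3
Reactants: 6 3,4-bis(ArO)cyclobut-3-ene-1,2-dione
Product: 7 rac-2,3-bis(ArO)-4-hydroxycyclobut-2-en-1-one
Conditions: LiAlH(OtBu)3 (1.05 equiv), THF, –78 °C; pH 7 phosphate buffer at –78 °C
Reagents that add atoms: none
Why: 1,2-Reduction of one carbonyl of a squarate diester by LiAlH(OtBu)3 is known to stop at the 4-hydroxycyclobutenone because the remaining carbonyl is a deactivated vinylogous ester, and since 6 is symmetric no regiochemical choice arises, while the chromone carbonyls and the aryl chlorides should not react at –78 °C.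

Step 4
Reactants: 7 rac-2,3-bis(ArO)-4-hydroxycyclobut-2-en-1-one
Product: 8 rac-2-(ArO)-4-hydroxy-3-methoxycyclobut-2-en-1-one
Conditions: MeOH–THF (1:1), Et3N (1.5 equiv), DMAP (10 mol %), 0 °C
Reagents that add atoms: methanol, CO
Why: Only the aryloxy group on C3 is β to the carbonyl and thus a vinylogous aryl ester, so addition–elimination by methanol (vinylogous transesterification, downhill because phenoxide is the better leaving group) should replace it alone, which fixes ArO on the α-carbon and OMe on the β-carbon and returns one equivalent of 4 for reuse.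

Step 5
Reactants: 8 rac-2-(ArO)-4-hydroxy-3-methoxycyclobut-2-en-1-one
Product: 9 rac-2-(ArO)-4-chloro-3-methoxycyclobut-2-en-1-one
Conditions: SOCl2 (1.2 equiv), pyridine (1.5 equiv), CH2Cl2, –20 to 0 °C
Reagents that add atoms: thionyl chloride, O=S(Cl)Cl
Why: Chlorosulfite formation followed by chloride displacement under pyridine buffering (Darzens-type alcohol to chloride conversion) should give the 4-chlorocyclobutenone used in cross-coupling, and the aryl group on the C2 oxygen cannot be lost by dealkylation as an alkyl group could.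

Step 6
Reactants: 10 4-methoxyphenylacetic acid
Product: 11 N-methoxy-2-(4-methoxyphenyl)-N-methylacetamide
Conditions: CDI, CH2Cl2, rt; then MeNH(OMe)·HCl, rt
Reagents that add atoms: N,O-dimethylhydroxylamine hydrochloride, CNOC.Cl
Why: Activation as the acyl imidazole and aminolysis is the standard Weinreb amide formation and tolerates the anisyl group.

Step 7
Reactants: 11 N-methoxy-2-(4-methoxyphenyl)-N-methylacetamide; 12 (E)-1,2-bis(tributylstannyl)ethene
Product: 14 (E)-1-(4-methoxyphenyl)-4-(tributylstannyl)but-3-en-2-one, via (E)-2-(tributylstannyl)vinyllithium 13 (not isolated)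
Conditions: 12, n-BuLi (1.05 equiv), THF, –78 °C; then 11, –78 to –40 °C; sat. aq. NH4Cl
Reagents that add atoms: none
Why: Tin–lithium exchange on one stannyl group proceeds with retention of the E geometry, and addition of the vinyllithium to the Weinreb amide stops at the chelated tetrahedral intermediate, so the β-stannyl enone should appear only on work-up (Weinreb ketone synthesis).

Step 8
Reactants: 9 rac-2-(ArO)-4-chloro-3-methoxycyclobut-2-en-1-one; 14 (E)-1-(4-methoxyphenyl)-4-(tributylstannyl)but-3-en-2-one
Product: 15 rac-2-(ArO)-3-methoxy-4-[(E)-4-(4-methoxyphenyl)-3-oxobut-1-en-1-yl]cyclobut-2-en-1-one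
Conditions: PdCl2(PhCN)2 (5 mol %), tri(2-furyl)phosphine (10 mol %), CuI (10 mol %), dioxane, 25–40 °C; aq. KF work-up, chromatography at rt
Reagents that add atoms: none
Why: Oxidative addition of the allylic C–Cl bond to zerovalent palladium gives an η3-oxocyclobutenyl complex that should transmetalate with the vinylstannane and eliminate at the unsubstituted terminus C4 with retention of alkene geometry (Stille coupling of 4-chlorocyclobutenones), and the low temperature keeps the four-membered ring closed and the aryl chloride untouched.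

Step 9
Reactants: 15 rac-2-(ArO)-3-methoxy-4-[(E)-4-(4-methoxyphenyl)-3-oxobut-1-en-1-yl]cyclobut-2-en-1-one
Product: 18 1-[3-(ArO)-2-hydroxy-4-methoxyphenyl]-2-(4-methoxyphenyl)ethan-1-one, via dienylketene 16 (not isolated), via 6-acylcyclohexa-2,4-dienone 17 (not isolated)
Conditions: toluene (0.02 M), 100 °C, argon, base-free
Reagents that add atoms: none
Why: Heating should open the C1–C4 bond of the cyclobutenone in a conrotatory four-electron process to dienylketene 16, the known thermal ring expansion of 4-alkenylcyclobutenones to phenols. Ring A then closes by a thermal disrotatory six-electron electrocyclisation that joins the ketene carbon (future C8a) to the enone α-carbon (future C4a), and the 6-acylcyclohexadienone 17 enolises irreversibly to the hydrogen-bonded phenol. No stereocentre results, because the racemic C4 centre of 15 and the transient sp3 carbon of 17 both become aromatic carbons. The step needs the ketene isomer with the alkenyl group rotated inward; ring opening is reversible, so the outward isomer returns to 15 while the inward isomer is consumed. The substituent order OH (C8a), OAr (C8), OMe (C7), H, H, acyl (C4a) is fixed by the connectivity of 15 set in steps 2 to 5, and dilute aprotic conditions keep the ketene from being trapped and the acidic ring C–H from isomerising.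

Step 10
Reactants: 18 1-[3-(ArO)-2-hydroxy-4-methoxyphenyl]-2-(4-methoxyphenyl)ethan-1-one
Product: 20 8-chloro-5,7-dimethoxy-3-(4-{[7-methoxy-3-(4-methoxyphenyl)-4-oxo-4H-chromen-8-yl]oxy}phenyl)-4H-chromen-4-one (tetra-O-methylbisoflavolin G), via enaminone 19 (not isolated)
Conditions: Me2NCH(OMe)2 (3 equiv), toluene, 90 °C
Reagents that add atoms: N,N-dimethylformamide dimethyl acetal, COC(OC)N(C)C
Why: The acetal condenses with the activated methylene to an enaminone, and the ortho phenol then adds in conjugate fashion and expels dimethylamine to close the pyranone (standard isoflavone synthesis from 2-hydroxydeoxybenzoins).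

Step 11
Reactants: 20 tetra-O-methylbisoflavolin G
Product: 21 bisoflavolin G
Conditions: BBr3 (12 equiv), CH2Cl2, –78 °C to rt; MeOH, then water
Reagents that add atoms: none
Why: BBr3 cleaves aryl methyl ethers by bromide attack on the methyl carbon of the boron-complexed ether, whereas the diaryl ether offers no sp3 carbon for that attack and the aryl chloride and both chromones are inert, so all four methyl groups should be removed with the skeleton intact.

**Compound list**

1 | 2-chloro-3,5-dimethoxyphenol | COc1cc(O)c(Cl)c(OC)c1 | starting material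
2 | 4-hydroxyphenylacetic acid | OC(=O)Cc1ccc(O)cc1 | starting material
3 | 1-(3-chloro-2-hydroxy-4,6-dimethoxyphenyl)-2-(4-hydroxyphenyl)ethan-1-one | COc1cc(OC)c(C(=O)Cc2ccc(O)cc2)c(O)c1Cl | intermediate (not isolated)
4 | 8-chloro-3-(4-hydroxyphenyl)-5,7-dimethoxy-4H-chromen-4-one | Oc1ccc(-c2coc3c(Cl)c(OC)cc(OC)c3c2=O)cc1 | intermediate
5 | squaric acid dichloride (3,4-dichlorocyclobut-3-ene-1,2-dione) | ClC1=C(Cl)C(=O)C1=O | starting material
6 | 3,4-bis[4-(8-chloro-5,7-dimethoxy-4-oxo-4H-chromen-3-yl)phenoxy]cyclobut-3-ene-1,2-dione | O=C1C(=O)C(Oc2ccc(-c3coc4c(Cl)c(OC)cc(OC)c4c3=O)cc2)=C1Oc1ccc(-c2coc3c(Cl)c(OC)cc(OC)c3c2=O)cc1 | intermediate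
7 | rac-2,3-bis[4-(8-chloro-5,7-dimethoxy-4-oxo-4H-chromen-3-yl)phenoxy]-4-hydroxycyclobut-2-en-1-one | O=C1C(Oc2ccc(-c3coc4c(Cl)c(OC)cc(OC)c4c3=O)cc2)=C(Oc2ccc(-c3coc4c(Cl)c(OC)cc(OC)c4c3=O)cc2)C1O | intermediate
8 | rac-2-[4-(8-chloro-5,7-dimethoxy-4-oxo-4H-chromen-3-yl)phenoxy]-4-hydroxy-3-methoxycyclobut-2-en-1-one | O=C1C(Oc2ccc(-c3coc4c(Cl)c(OC)cc(OC)c4c3=O)cc2)=C(OC)C1O | intermediate
9 | rac-2-[4-(8-chloro-5,7-dimethoxy-4-oxo-4H-chromen-3-yl)phenoxy]-4-chloro-3-methoxycyclobut-2-en-1-one | O=C1C(Oc2ccc(-c3coc4c(Cl)c(OC)cc(OC)c4c3=O)cc2)=C(OC)C1Cl | intermediate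
10 | 4-methoxyphenylacetic acid | COc1ccc(CC(=O)O)cc1 | starting material
11 | N-methoxy-2-(4-methoxyphenyl)-N-methylacetamide | COc1ccc(CC(=O)N(C)OC)cc1 | intermediate
12 | (E)-1,2-bis(tributylstannyl)ethene | CCCC[Sn](CCCC)(CCCC)/C=C/[Sn](CCCC)(CCCC)CCCC | starting material
13 | (E)-2-(tributylstannyl)vinyllithium | [Li]/C=C/[Sn](CCCC)(CCCC)CCCC | intermediate (not isolated)
14 | (E)-1-(4-methoxyphenyl)-4-(tributylstannyl)but-3-en-2-one | COc1ccc(CC(=O)/C=C/[Sn](CCCC)(CCCC)CCCC)cc1 | intermediate
15 | rac-2-[4-(8-chloro-5,7-dimethoxy-4-oxo-4H-chromen-3-yl)phenoxy]-3-methoxy-4-[(E)-4-(4-methoxyphenyl)-3-oxobut-1-en-1-yl]cyclobut-2-en-1-one | O=C1C(Oc2ccc(-c3coc4c(Cl)c(OC)cc(OC)c4c3=O)cc2)=C(OC)C1/C=C/C(=O)Cc1ccc(OC)cc1 | intermediate (key-step precursor)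
16 | (3E,5E)-2-(ArO)-3-methoxy-8-(4-methoxyphenyl)octa-1,3,5-triene-1,7-dione, the dienylketene with C2 and C5 cis about C3=C4 | O=C=C(Oc1ccc(-c2coc3c(Cl)c(OC)cc(OC)c3c2=O)cc1)/C(OC)=C\C=C\C(=O)Cc1ccc(OC)cc1 | intermediate (not isolated)
17 | rac-2-(ArO)-3-methoxy-6-[2-(4-methoxyphenyl)acetyl]cyclohexa-2,4-dien-1-one | O=C1C(Oc2ccc(-c3coc4c(Cl)c(OC)cc(OC)c4c3=O)cc2)=C(OC)C=CC1C(=O)Cc1ccc(OC)cc1 | intermediate (not isolated)
18 | 1-{3-[4-(8-chloro-5,7-dimethoxy-4-oxo-4H-chromen-3-yl)phenoxy]-2-hydroxy-4-methoxyphenyl}-2-(4-methoxyphenyl)ethan-1-one | COc1ccc(CC(=O)c2ccc(OC)c(Oc3ccc(-c4coc5c(Cl)c(OC)cc(OC)c5c4=O)cc3)c2O)cc1 | intermediate (key-step product)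
19 | 1-[3-(ArO)-2-hydroxy-4-methoxyphenyl]-3-(dimethylamino)-2-(4-methoxyphenyl)prop-2-en-1-one (alkene geometry not defined) | COc1ccc(C(=CN(C)C)C(=O)c2ccc(OC)c(Oc3ccc(-c4coc5c(Cl)c(OC)cc(OC)c5c4=O)cc3)c2O)cc1 | intermediate (not isolated)
20 | 8-chloro-5,7-dimethoxy-3-(4-{[7-methoxy-3-(4-methoxyphenyl)-4-oxo-4H-chromen-8-yl]oxy}phenyl)-4H-chromen-4-one | COc1ccc(-c2coc3c(Oc4ccc(-c5coc6c(Cl)c(OC)cc(OC)c6c5=O)cc4)c(OC)ccc3c2=O)cc1 | intermediate
21 | bisoflavolin G | O=c1c(-c2ccc(O)cc2)coc2c(Oc3ccc(-c4coc5c(Cl)c(O)cc(O)c5c4=O)cc3)c(O)ccc12 | target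

**Step count**

Total: 11 steps. Longest linear sequence: 9 steps (steps 1, 2, 3, 4, 5, 8, 9, 10, 11).

**Steps most likely to fail**

Step 5. The activated alcohol derivative may ionise, and chloride or adventitious water may then be captured at the aryloxy-bearing ring carbon instead of at C4, which would end in loss of the aryloxy group on work-up. The fallback avoids the chloride. It sets out from 8, which is acetylated (Ac2O, pyridine, DMAP, 0 °C) to rac-4-acetoxy-2-(ArO)-3-methoxycyclobut-2-en-1-one F1. This allylic acetate is coupled directly with stannane 14 (Pd2(dba)3, tri(2-furyl)phosphine, LiCl, DMF, rt) through the same η3-oxocyclobutenyl palladium intermediate, as in the known coupling of allylic acetates with vinylstannanes. The fallback comes back to the route at 15.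

Step 8. Transmetalation of the electron-poor β-stannyl enone may be slow. The palladium allyl intermediate could then decompose or couple at the aryloxy-bearing terminus, or the temperature needed could open the ring prematurely. The fallback uses a more nucleophilic stannane at the alcohol oxidation level. It sets out from 14, which is reduced (NaBH4, CeCl3·7H2O, MeOH, –40 °C) to rac-(E)-1-(4-methoxyphenyl)-4-(tributylstannyl)but-3-en-2-ol F2. Coupling of this stannane with chloride 9 under the catalyst of step 8 should give 2-(ArO)-4-[(E)-3-hydroxy-4-(4-methoxyphenyl)but-1-en-1-yl]-3-methoxycyclobut-2-en-1-one F3 as a mixture of diastereomers. Oxidation of the allylic alcohol with MnO2 (CH2Cl2, rt) returns to the route at 15.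

Step 3. Both carbonyls of the diaryl squarate are strongly activated, so over-reduction or hydride attack at an aryloxy-bearing ring carbon with expulsion of phenoxide may compete, and 6 may be poorly soluble at –78 °C. The fallback uses a mixed squarate with only one aryloxy group. It sets out from 5 and 4. Dichloride 5 and one equivalent of methanol (CH2Cl2, 0 °C) give 3-chloro-4-methoxycyclobut-3-ene-1,2-dione F4. Displacement of its chloride by phenol 4 (iPr2NEt, CH2Cl2, 0 °C) gives 3-(ArO)-4-methoxycyclobut-3-ene-1,2-dione F5. Reduction with LiAlH(OtBu)3 (THF, –78 °C) should go to the carbonyl that is vinylogous to the weaker donor, the aryloxy group, and lead directly to 8, where the fallback rejoins the route; step 4 is then not needed. Here the regiochemistry rests on electronic discrimination between two carbonyls, which is why this is the fallback and not the main line.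

**Further compounds**

F1 | step 5 | rac-4-acetoxy-2-[4-(8-chloro-5,7-dimethoxy-4-oxo-4H-chromen-3-yl)phenoxy]-3-methoxycyclobut-2-en-1-one | CC(=O)OC1C(=O)C(Oc2ccc(-c3coc4c(Cl)c(OC)cc(OC)c4c3=O)cc2)=C1OC
F2 | step 8 | rac-(E)-1-(4-methoxyphenyl)-4-(tributylstannyl)but-3-en-2-ol | COc1ccc(CC(O)/C=C/[Sn](CCCC)(CCCC)CCCC)cc1
F3 | step 8 | 2-[4-(8-chloro-5,7-dimethoxy-4-oxo-4H-chromen-3-yl)phenoxy]-4-[(E)-3-hydroxy-4-(4-methoxyphenyl)but-1-en-1-yl]-3-methoxycyclobut-2-en-1-one (mixture of diastereomers) | O=C1C(Oc2ccc(-c3coc4c(Cl)c(OC)cc(OC)c4c3=O)cc2)=C(OC)C1/C=C/C(O)Cc1ccc(OC)cc1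
F4 | step 3 | 3-chloro-4-methoxycyclobut-3-ene-1,2-dione | COC1=C(Cl)C(=O)C1=O
F5 | step 3 | 3-[4-(8-chloro-5,7-dimethoxy-4-oxo-4H-chromen-3-yl)phenoxy]-4-methoxycyclobut-3-ene-1,2-dione | COC1=C(Oc2ccc(-c3coc4c(Cl)c(OC)cc(OC)c4c3=O)cc2)C(=O)C1=O
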